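**Retrosynthetic overview**

1. Target 14 ⇒ 4-bromoveratrole 11 + acyclic homoallylic hydrogen oxalate 10. One cascade makes the lactone C2–C3 bond (5-exo closure of an alkoxycarbonyl radical) and then the bond from the exocyclic CH2 on C3 to C1 of the 3,4-dimethoxyphenyl ring (nickel).
2. Enabling feature: the benzylic CH2 is exocyclic on C3, next to the lactone carbonyl C2, so an O1–C2 acyl radical closing on a C3=CH2 vinyl group puts the radical exactly on that CH2. C3–H is α to the C=O, so C3 can be equilibrated to trans relative to the fixed C4.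
3. 10 ⇒ alcohol 8 + oxalyl chloride; 8 ⇒ imide 7 by reductive removal of the auxiliary.
4. 7 ⇒ crotonimide 4 + 3,4,5-trimethoxybenzyl bromide 5 (deconjugative Evans alkylation sets the future C4); 4 ⇒ oxazolidinone 1 + crotonyl chloride 2.
5. Ring order: the γ-lactone is the only ring formed, and it is formed last, in the key step.

Key step: step 5

Remark: the SMILES is read as the trans-(3R,4R) lactone; lactone numbering O1, C2 (C=O), C3 (α), C4 (β), C5 (OCH2) is used throughout.

**Step 1**
Reactants: 1 (R)-4-benzyl-2-oxazolidinone; 2 (E)-but-2-enoyl chloride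
Product: 4 (R)-4-benzyl-3-[(E)-but-2-enoyl]oxazolidin-2-one, via N-lithio oxazolidinone 3 (not isolated)
Conditions: n-BuLi, THF, −78 °C; then 2, −78 → 0 °C
Reagents that add atoms: none
Why: N-acylation of the lithiated oxazolidinone with an acid chloride (standard Evans imide formation) should proceed cleanly at low temperature and does not touch the stereocentre of the auxiliary.

**Step 2**
Reactants: 4 (R)-4-benzyl-3-[(E)-but-2-enoyl]oxazolidin-2-one; 5 3,4,5-trimethoxybenzyl bromide
Product: 7 (R)-4-benzyl-3-[(R)-2-(3,4,5-trimethoxybenzyl)but-3-enoyl]oxazolidin-2-one, via sodium dienolate 6 (not isolated)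
Conditions: NaHMDS, THF, −78 °C; then 5, −78 → −40 °C; cold aq. NH4Cl work-up
Reagents that add atoms: none
Why: Evans-type deconjugative alkylation: γ-deprotonation of the s-cis crotonimide should give the chelated (Z)-dienolate, which takes the benzylic bromide at the α-carbon on the face opposite the C4 benzyl group of the auxiliary, setting the (R) centre that becomes C4 of the lactone and moving the double bond out of conjugation.

**Step 3**
Reactants: 7 (R)-4-benzyl-3-[(R)-2-(3,4,5-trimethoxybenzyl)but-3-enoyl]oxazolidin-2-one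
Product: 8 (R)-2-(3,4,5-trimethoxybenzyl)but-3-en-1-ol
Conditions: LiBH4, H2O (1 equiv), Et2O, 0 °C
Reagents that add atoms: none
Why: Reductive cleavage of the N-acyl oxazolidinone by hydride attack at the exocyclic carbonyl should release the primary alcohol and the recoverable auxiliary without epimerising the allylic stereocentre or reducing the terminal alkene.

**Step 4**
Reactants: 8 (R)-2-(3,4,5-trimethoxybenzyl)but-3-en-1-ol
Product: 10 (R)-2-(3,4,5-trimethoxybenzyl)but-3-en-1-yl hydrogen oxalate, via alkyl chlorooxoacetate 9 (not isolated)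
Conditions: (COCl)2 (excess), Et2O, 0 °C → rt; then H2O, 0 °C
Reagents that add atoms: oxalyl chloride ClC(=O)C(=O)Cl; water O
Why: O-acylation of the primary alcohol with oxalyl chloride followed by hydrolysis of the remaining acid chloride gives the alkyl hydrogen oxalate, the standard activation of an alcohol for photoredox oxalate chemistry; the stereocentre is not involved.

**Step 5**
Reactants: 10 (R)-2-(3,4,5-trimethoxybenzyl)but-3-en-1-yl hydrogen oxalate; 11 4-bromo-1,2-dimethoxybenzene (4-bromoveratrole)
Product: 14 (3R,4R)-3-(3,4-dimethoxybenzyl)-4-(3,4,5-trimethoxybenzyl)dihydrofuran-2(3H)-one, via cesium oxalate 12 (not isolated), via cis-lactone 13 (not isolated)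
Conditions: CsHCO3, Ir[dF(CF3)ppy]2(dtbbpy)PF6 (1 mol%), NiBr2·glyme/dtbbpy (5 mol%), degassed dioxane/DMSO (dilute), blue LEDs, rt; then DBU (cat.), 40 °C
Reagents that add atoms: none
Why: Proposed new method: the cesium oxalate 12 formed in the flask is oxidised by the excited Ir(III) photocatalyst and loses CO2 to a primary alkoxycarbonyl radical, whose acyl carbon adds to the internal vinyl carbon and leaves a primary radical on the exocyclic CH2; this radical is taken up by nickel, which has inserted into the C–Br bond of 11, and reductive elimination from aryl(alkyl)Ni(III) forms the CH2–aryl bond while Ir(II) returns Ni(I) to Ni(0). The closest known reaction type is the Ir/Ni alkoxycarbonyl radical cyclisation–cross-coupling cascade of homoallylic oxalates of tertiary alcohols with aryl halides, supported by tin-mediated 5-exo cyclisations of alkoxycarbonyl radicals from primary homoallylic selenocarbonates; new here are the primary oxalate and the stereocentre beside the alkene. The γ-lactone closes in the 5-exo-trig mode (C2 onto C3, radical on the exocyclic carbon). The new C3 centre is controlled by C4: in the chair-like transition state the 3,4,5-trimethoxybenzyl group sits pseudo-equatorial, so the exocyclic CH2 should end up trans to it, and DBU added to the same flask epimerises any cis-lactone 13 through the C3 enolate to the more stable trans isomer, C4 having no acidic hydrogen. The step needs ring closure to outrun capture of the alkoxycarbonyl radical by nickel (aryl ester) and a second loss of CO2; a primary alkoxycarbonyl radical decarboxylates slowly, and low nickel loading with high dilution favours the unimolecular closure. The position of the new bond on the arene is fixed by the bromine of 11, so only the 3,4-dimethoxyphenyl isomer can form.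

**Compound list**

1 | (R)-4-benzyl-2-oxazolidinone | O=C1N[C@H](Cc2ccccc2)CO1 | starting material
2 | (E)-but-2-enoyl chloride (crotonyl chloride) | C/C=C/C(Cl)=O | starting material
3 | lithium (R)-4-benzyl-2-oxooxazolidin-3-ide | [Li+].O=C1[N-][C@H](Cc2ccccc2)CO1 | intermediate
4 | (R)-4-benzyl-3-[(E)-but-2-enoyl]oxazolidin-2-one | C/C=C/C(=O)N1[C@H](Cc2ccccc2)COC1=O | intermediate
5 | 3,4,5-trimethoxybenzyl bromide | COc1cc(CBr)cc(OC)c1OC | starting material
6 | sodium (Z)-dienolate of 4 | [Na+].C=C/C=C(\[O-])N1[C@H](Cc2ccccc2)COC1=O | intermediate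
7 | (R)-4-benzyl-3-[(R)-2-(3,4,5-trimethoxybenzyl)but-3-enoyl]oxazolidin-2-one | C=C[C@@H](Cc1cc(OC)c(OC)c(OC)c1)C(=O)N1[C@H](Cc2ccccc2)COC1=O | intermediate
8 | (R)-2-(3,4,5-trimethoxybenzyl)but-3-en-1-ol | OC[C@@H](C=C)Cc1cc(OC)c(OC)c(OC)c1 | intermediate
9 | (R)-2-(3,4,5-trimethoxybenzyl)but-3-en-1-yl chlorooxoacetate | O=C(Cl)C(=O)OC[C@@H](C=C)Cc1cc(OC)c(OC)c(OC)c1 | intermediate
10 | (R)-2-(3,4,5-trimethoxybenzyl)but-3-en-1-yl hydrogen oxalate | OC(=O)C(=O)OC[C@@H](C=C)Cc1cc(OC)c(OC)c(OC)c1 | intermediate
11 | 4-bromo-1,2-dimethoxybenzene | COc1ccc(Br)cc1OC | starting material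
12 | cesium (R)-2-(3,4,5-trimethoxybenzyl)but-3-en-1-yl oxalate | [Cs+].[O-]C(=O)C(=O)OC[C@@H](C=C)Cc1cc(OC)c(OC)c(OC)c1 | intermediate
13 | (3S,4R)-3-(3,4-dimethoxybenzyl)-4-(3,4,5-trimethoxybenzyl)dihydrofuran-2(3H)-one (cis) | COc1ccc(C[C@@H]2C(=O)OC[C@@H]2Cc2cc(OC)c(OC)c(OC)c2)cc1OC | intermediate
14 | (3R,4R)-3-(3,4-dimethoxybenzyl)-4-(3,4,5-trimethoxybenzyl)dihydrofuran-2(3H)-one (trans) | COc1ccc(C[C@H]2C(=O)OC[C@@H]2Cc2cc(OC)c(OC)c(OC)c2)cc1OC | target

**Totals**

Total step count: 5. Longest linear sequence: 5 steps (1 → 4 → 7 → 8 → 10 → 14).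

**Steps most likely to fail**

1. Step 5 (proposed new method). What may go wrong: nickel may intercept the alkoxycarbonyl radical before ring closure, giving aryl ester coupling instead of the cascade. The cyclised primary radical may also attack the neighbouring trimethoxyphenyl ring, or β-hydride elimination may occur at nickel after capture. Incomplete trans selectivity is already covered by the in-flask equilibration.
 Fallback (known chemistry only; sets out from alcohol 8 and comes back at target 14): hydroboration–oxidation of the vinyl group (9-BBN, THF; NaOH, H2O2) should give (R)-2-(3,4,5-trimethoxybenzyl)butane-1,4-diol F1. TEMPO/PhI(OAc)2 oxidative lactonisation, which starts at the less hindered CH2OH, should give (R)-4-(3,4,5-trimethoxybenzyl)dihydrofuran-2(3H)-one F2. The lithium enolate (LiHMDS, THF, −78 °C) with Eschenmoser's salt should give the Mannich base (3S,4R)-3-[(dimethylamino)methyl]-4-(3,4,5-trimethoxybenzyl)dihydrofuran-2(3H)-one F3. MeI converts it into the methiodide F4, and NaHCO3 eliminates the ammonium group to give (R)-3-methylene-4-(3,4,5-trimethoxybenzyl)dihydrofuran-2(3H)-one F5. Rh(I)-catalysed 1,4-addition of 3,4-dimethoxyphenylboronic acid ([Rh(cod)OH]2, dioxane/H2O, 60 °C; Hayashi–Miyaura type, with protonation of the rhodium enolate) then forms the same aryl–CH2 bond. DBU equilibration of any cis-lactone 13 gives 14.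

2. Step 2. What may go wrong: γ- instead of α-alkylation of the dienolate, base-mediated migration of the double bond back into conjugation (which erases the new stereocentre), or incomplete facial selectivity.
 Fallback (sets out from bromide 5 and comes back at alcohol 8, bypassing the auxiliary): 5 is converted (Mg, 2-MeTHF, 0 °C, slow addition) into 3,4,5-trimethoxybenzylmagnesium bromide F6. Copper-catalysed asymmetric SN2′ allylic alkylation of commercial (E)-1,4-dibromobut-2-ene (CuTC, chiral phosphoramidite ligand of the enantiomeric series that leads to the R product, CH2Cl2, −78 °C) should give (R)-5-[2-(bromomethyl)but-3-en-1-yl]-1,2,3-trimethoxybenzene F7. KOAc in DMF displaces the primary bromide to give (R)-2-(3,4,5-trimethoxybenzyl)but-3-en-1-yl acetate F8, and K2CO3/MeOH releases 8.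

3. Step 3. What may go wrong: hydride attack at the endocyclic carbamate carbonyl (ring opening of the auxiliary, favoured by the α-branched acyl group), or alkoxide-induced migration of the double bond with loss of the stereocentre.
 Fallback (sets out from imide 7 and comes back at alcohol 8): LiOH/H2O2 (THF/H2O, 0 °C), in which hydroperoxide attacks the exocyclic carbonyl selectively, should give (R)-2-(3,4,5-trimethoxybenzyl)but-3-enoic acid F9. LiAlH4 (Et2O, 0 °C) then reduces the acid to 8 without touching the isolated alkene.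

**Further compounds**

F1 | step 5 | (R)-2-(3,4,5-trimethoxybenzyl)butane-1,4-diol | OC[C@@H](CCO)Cc1cc(OC)c(OC)c(OC)c1
F2 | step 5 | (R)-4-(3,4,5-trimethoxybenzyl)dihydrofuran-2(3H)-one | O=C1OC[C@@H](C1)Cc2cc(OC)c(OC)c(OC)c2
F3 | step 5 | (3S,4R)-3-[(dimethylamino)methyl]-4-(3,4,5-trimethoxybenzyl)dihydrofuran-2(3H)-one | CN(C)C[C@H]1C(=O)OC[C@@H]1Cc2cc(OC)c(OC)c(OC)c2
F4 | step 5 | trimethyl{[(3S,4R)-2-oxo-4-(3,4,5-trimethoxybenzyl)tetrahydrofuran-3-yl]methyl}ammonium iodide | C[N+](C)(C)C[C@H]1C(=O)OC[C@@H]1Cc2cc(OC)c(OC)c(OC)c2.[I-]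
F5 | step 5 | (R)-3-methylene-4-(3,4,5-trimethoxybenzyl)dihydrofuran-2(3H)-one | C=C1C(=O)OC[C@@H]1Cc2cc(OC)c(OC)c(OC)c2
F6 | step 2 | 3,4,5-trimethoxybenzylmagnesium bromide | COc1cc(C[Mg]Br)cc(OC)c1OC
F7 | step 2 | (R)-5-[2-(bromomethyl)but-3-en-1-yl]-1,2,3-trimethoxybenzene | BrC[C@@H](C=C)Cc1cc(OC)c(OC)c(OC)c1
F8 | step 2 | (R)-2-(3,4,5-trimethoxybenzyl)but-3-en-1-yl acetate | CC(=O)OC[C@@H](C=C)Cc1cc(OC)c(OC)c(OC)c1
F9 | step 3 | (R)-2-(3,4,5-trimethoxybenzyl)but-3-enoic acid | C=C[C@@H](Cc1cc(OC)c(OC)c(OC)c1)C(=O)O
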